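Zanthobisquinolone consists of two identical 4-hydroxy-1-methylquinolin-2(1H)-one rings joined at their C3 atoms by one CH2 at the formaldehyde oxidation level. Each C3 is the nucleophilic α-carbon between the C2 lactam carbonyl and the C4 enol. The route cuts one C3–CH2 bond and forms it in a three-component domino Knoevenagel–Michael reaction. One quinolone condenses with formaldehyde to a transient 3-methylidenequinoline-2,4-dione, and C3 of a second quinolone attacks its exocyclic CH2. The precursor of the bond-forming event is therefore this quinone-methide-like enedione, made in the flask from the commercial quinolone and formaldehyde.

Key step: step 1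

Remark: the target has no stereocentre, stereogenic axis or stereogenic double bond, so it is achiral and needs no stereocontrol. It is drawn as the bis(4-hydroxy-2-quinolone) tautomer.

Step 1
Reactants: 1 4-hydroxy-1-methylquinolin-2(1H)-one (2 equiv); 2 formaldehyde (0.5 equiv relative to 1)
Product: 5 zanthobisquinolone [3,3'-methylenebis(4-hydroxy-1-methylquinolin-2(1H)-one)], via 4-hydroxy-3-(hydroxymethyl)-1-methylquinolin-2(1H)-one 3 (not isolated), via 1-methyl-3-methylidenequinoline-2,4(1H,3H)-dione 4 (not isolated)
Conditions: 37% aq. CH2O (slow addition), EtOH, reflux; cool, filter the precipitate
Reagents that add atoms: formaldehyde, C=O (this is compound 2 of the Reactants line; it supplies the bridging CH2 and no further reagent adds atoms)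
Why: Enol 1 adds through C3 to formaldehyde (the aldol stage of a Knoevenagel condensation) to give 3, which loses water to the quinone-methide-like enedione 4; a second molecule of 1 then adds through its C3 to the exocyclic CH2 of 4 (Michael addition), and tautomerisation gives the bis-enol 5. The closest known reaction type is the domino Knoevenagel–Michael condensation of cyclic 1,3-dicarbonyl enols with aldehydes, as in the formation of dicoumarol from 4-hydroxycoumarin and formaldehyde. No ring is closed and no stereocentre is created, since 5 is achiral. The step needs C3- over O-attack, and it needs 4 to be intercepted by 1 before it dimerises by hetero-Diels–Alder reaction or is hydroxymethylated further. The soft enol carbon C3 and the reversibility of any O-adduct should secure the first, and keeping 1 in excess over slowly added formaldehyde should secure the second. The sparingly soluble, doubly hydrogen-bonded product is expected to crystallise from hot ethanol and so pull the equilibria forward.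

Compound list
1 | 4-hydroxy-1-methylquinolin-2(1H)-one | Cn1c(=O)cc(O)c2ccccc21 | starting material
2 | formaldehyde (used as 37% aqueous solution) | C=O | starting material
3 | 4-hydroxy-3-(hydroxymethyl)-1-methylquinolin-2(1H)-one | Cn1c(=O)c(CO)c(O)c2ccccc21 | intermediate
4 | 1-methyl-3-methylidenequinoline-2,4(1H,3H)-dione | CN1C(=O)C(=C)C(=O)c2ccccc21 | intermediate
5 | zanthobisquinolone, 3,3'-methylenebis(4-hydroxy-1-methylquinolin-2(1H)-one) | Cn1c(=O)c(Cc2c(O)c3ccccc3n(C)c2=O)c(O)c2ccccc21 | target

Total step count: 1
Longest linear sequence: 1

Steps most likely to fail
The route has a single step, so only one entry can be given.

Step 1. What may go wrong: the transient enedione 4 may be consumed by hetero-Diels–Alder self-dimerisation or by further reaction with formaldehyde (hydroxymethylation, oligomer formation) faster than the second quinolone traps it. Alternatively, the sequence may stall at the hydroxymethyl stage 3 if dehydration is slow. Either process would lower the conversion to the 2:1 adduct.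

Fallback: the one-pot three-component reaction is replaced by a two-stage coupling that uses an isolable precursor of 4. It sets out from compound 1. Aminomethylation with Eschenmoser's salt (N,N-dimethylmethyleneiminium iodide, Et3N, CH2Cl2, 0 °C to rt; Mannich reaction at C3) should give 3-[(dimethylamino)methyl]-4-hydroxy-1-methylquinolin-2(1H)-one F1. This Mannich base is then heated with one further equivalent of 1 in toluene at reflux. Thermal loss of dimethylamine should release 4 slowly, with no free formaldehyde present and with the nucleophile always in excess, so that Michael addition of 1 through C3 should dominate. The fallback comes back to the route at compound 5, the target.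

Further compounds
F1 | step 1 | 3-[(dimethylamino)methyl]-4-hydroxy-1-methylquinolin-2(1H)-one | CN(C)Cc1c(O)c2ccccc2n(C)c1=O
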